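The ratio that set my course was the solid substrate lost per litre by 4.00 h, dawn over noon: 1.01, more than the ratio of the charges taken the same way, 0.453. So in these two runs the solid behaved like a reservoir whose outflow ignored its size, and percent of charge looked like the wrong currency.

| flask | solid substrate | gas phase | remark | time |
|---|---|---|---|---|
| dawn | 0.34 M | 31 mM (held) | run made earlier |  |
| noon | 0.75 M | 31 mM (held) | run made earlier |  |
| flask | 0.50 M | 31 mM (held) |  | 3.0 h |

| run | time / h | target / % | solid substrate / % |
|---|---|---|---|
| dawn | 0.250 | 0.6 | 92.1 |
| dawn | 0.500 | 0.5 | 85.6 |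
| dawn | 0.833 | 1.2 | 77.6 |
| dawn | 1.33 | 1.7 | 70.1 |
| dawn | 2.00 | 3.8 | 60.3 |
| dawn | 4.00 | 5.6 | 45.0 |
| noon | 0.250 | 0.1 | 96.5 |
| noon | 0.667 | 0.5 | 91.1 |
| noon | 1.33 | 0.7 | 86.8 |
| noon | 2.00 | 1.3 | 82.0 |
| noon | 3.00 | 2.4 | 78.4 |
| noon | 4.00 | 1.9 | 75.3 |

(scatter of a reading: 0.3 percentage points)

- solid substrate is a solid; its amount is given per volume of the solution
- the analysis behind the earlier runs scatters by 0.3 percentage points, standard deviation
- at the start none of the gas phase is in solution
- at the start none of the solid substrate is in solution

1. target at 3.0 h, in percent of the solid substrate charged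
2. concentration of dissolved gas in solution at 3.0 h, in percent of saturation

Did target follow the same currency? I averaged the dawn readings at 2.00 h and 4.00 h and multiplied by the dawn charge. That gave 0.0160 M, my c_P, the target per litre at 3.0 h while solid remains. Divided by the noon charge, c_P gave 2.13% against the noon reading of 2.4%, a gap of about the scatter.

Did the new charge last? Dawn had lost 0.187 M by 4.00 h, less than the 0.50 M charged here, so I expected solid to remain. My figure for target was therefore 3.20%. For the gas the readings gave me nothing.

The forecast said 2.9% of target (2.4% to 3.5%), lower than my figure, and 85% of saturation (45% to 99%), reasoning that “with ordinary stirring the solution should stay near saturation”.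

The flask gave 3.09% of target, and dissolved gas at 99.3% of saturation, higher than the forecast's 85%. At 3.00 h solid substrate still stood at 67.3% of the charge. Per litre, the target came to 0.0155 M, against c_P of 0.0160 M.

    gas phase ⇌ dissolved gas, rate k1*(csat - [dissolved gas]) (kL = 140 h⁻¹)
    starting material + dissolved gas → target (k = 3.78 M⁻¹ h⁻¹)
    dissolved gas + target → over-reacted product (k = 4.20 M⁻¹ h⁻¹)
    dissolved gas → decomposed reagent (k = 0.128 h⁻¹)
    dissolved gas + target → over-reaction product (k = 19.5 M⁻¹ h⁻¹)
    solid substrate ⇌ starting material, rate k6*(cs6 - [starting material]) while solid is left; crystals form when [starting material] > cs6 (solubility = 0.170 M, k = 0.682 h⁻¹)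

With the same flask charged at 0.20 M, c_P gave 8.00%. The computed target was 7.72%, with solid substrate at 18.3% of that charge.

(The numbers in the tables were computed for substances that don't exist, and the scatter is random.)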